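Start from the product: divide the L in the flask by the E charged. In the green run the last reading makes that 11.0 at 29 min. Call this L made per E charged the turnover count, the turnover number of the trade. The whole dispute below is about where that count goes next.

| flask | Z | G | E | time |
|---|---|---|---|---|
| green | 100 mM | 100 mM | 3.00 mM |  |
| grey | 40.0 mM | 40.0 mM | 3.00 mM |  |
| ochre | 100 mM | 100 mM | 1.50 mM |  |
| blue | 300 mM | 100 mM | 3.00 mM |  |
| teal | 100 mM | 100 mM | 3.00 mM | 170 min |

| run | time / min | [L] / mM |
|---|---|---|
| green run | 3.6 | 14.9 |
| green run | 7.2 | 22.4 |
| green run | 11 | 26.9 |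
| green run | 14 | 27.8 |
| green run | 18 | 29.6 |
| green run | 22 | 31.2 |
| green run | 25 | 31.0 |
| green run | 29 | 33.1 |
| grey run | 3.6 | 7.8 |
| grey run | 7.2 | 12.2 |
| grey run | 11 | 13.9 |
| grey run | 14 | 15.8 |
| grey run | 18 | 18.2 |
| grey run | 22 | 16.5 |
| grey run | 25 | 17.9 |
| grey run | 29 | 19.2 |
| ochre run | 3.6 | 8.7 |
| ochre run | 7.2 | 14.6 |
| ochre run | 11 | 16.7 |
| ochre run | 14 | 18.8 |
| ochre run | 18 | 21.3 |
| ochre run | 22 | 21.3 |
| ochre run | 25 | 21.4 |
| ochre run | 29 | 23.3 |
| blue run | 3.6 | 21.4 |
| blue run | 7.2 | 29.3 |
| blue run | 11 | 33.5 |
| blue run | 14 | 37.2 |
| blue run | 18 | 37.6 |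
| blue run | 22 | 37.5 |
| blue run | 25 | 40.4 |
| blue run | 29 | 37.9 |

(readings scatter by 0.8 mM)

- Overall: Z + G -> L, with E as catalyst.
- Constant volume, constant temperature.
- Bound and free are read together.
- An order is taken over about fifteen percent of the charge, up and down.

- reaction order in [G] at the outset, round the charge of the green run, defined at two percent of the Z turned into L
- reaction order in [Z] at the outset, round the charge of the green run, defined at two percent of the Z turned into L (one fixed amount of L, the same in the runs compared)
- L in the teal run at 170 min, as a share of the Z charged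

Teal is the green charge left standing for 170 min, so the count has to be carried far past the last reading. The charge leaves room for it, since 33.3 turnovers would use up the Z of green, well above the count read so far.

A second chemist says this flask is slow but alive. From 18 min to 29 min the green count rose by 0.106 min⁻¹. That pace, kept up for the remaining 141 min, adds 15.0 turnovers. The count would then stand at 26.0, still inside the room, and that is 78.0% of the Z.

The maker of the forecast says the flask is stopping. Over the first reading the green count rose by 1.38 min⁻¹, which is 13.0 times the late pace. A pace that has fallen so far can hardly be trusted to hold for 141 min, and the late rise itself is only 4.38 times the scatter of one reading. In the forecast's words, “The runs flatten far too early for Z or G to have run out”. Its numbers are 35% for teal, a count of 11.7, with order 0.7 in G and 0.45 in Z. The two counts differ by 14.3 turnovers, so the flask can tell them apart.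

The flask gives 33.1%, with order 0.64 in G and 0.32 in Z, the forecast's Z order standing higher.

    E + Z → EZ (182.4 M⁻¹ min⁻¹)
    EZ + G → Ze (31.68 M⁻¹ min⁻¹)
    Ze → L + E (5.436 min⁻¹)
    2 G → Xo (2.496 M⁻¹ min⁻¹)
    Z + G → L (0.1782 M⁻¹ min⁻¹)

Teal's count is 11.0, level with the 11.0 read in the green run at 29 min and under the second chemist's 26.0. The step taking G to Xo moves the readings by 42 times the scatter. In the grey run the count read at 29 min is 6.40, and at 47.4 min, where that flask's L comes to half of its Z, the count stands at 6.67, a gain of 0.267 turnovers over 18.4 min.

The data were computed for substances that don't exist; the scatter is artificial.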